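**Retrosynthetic overview**
1. Feature used: in the seven-membered ring C (C8, C9, C10, C11, C12, C13, C17), C8 lies between the ketone-level C9 (the hemiketal carbon) and the allylic C17 (CHMe) and carries ring A through C7H2. C8–C9 and C8–C17 are therefore cut together: C8 enters as the carbon of a diazoalkane that inserts into the C9–C17 bond of a six-membered C9 ketone fused to ring D.
2. Ring B (C3, C7, C8, C9, O, C4) is cut at the C9–O hemiketal bond: after the union the C4 hydroxyl is unmasked and closes onto C9.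
3. The six-membered ketone is cut at C10=C11 (ring-closing metathesis), at C12–C11 and C9–C10 (vinyl additions; C12 is set from C15 of the (S)-ketol of 2,2-dimethylcyclopentane-1,3-dione) and at C13–C17 (Negishi coupling). The C17 methyl comes from enolate alkylation and the C10/C11 oxygens from dihydroxylation.
4. C15 stays a silyl ether until after the union. C9 is then the only carbonyl, and C17–H is not the vinylogous 1,3-dicarbonyl proton that a C15 enone would make it (acidic enough to epimerise and to quench the diazoalkane). C11 and C15 are oxidised together at the end.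
5. Ring order: A bought, D from the dione, six-membered ring C by metathesis, seven-membered ring C by the insertion, ring B last by hemiketalisation.

Key step: step 19

Numbering: pyranone O1, C2 (C=O), C3, C4 (O-bearing), C5, C6; C7 = CH2; ring C = C8–C9–C10–C11–C12–C13–C17; ring D = C12–C13–C14–C15–C16 (C16 = CMe2). Faces: β is the face of rings C/D that carries the C12 oxygen, α the other face. In the target C9–OH and C12–OH are β; C10–OH, the C17 methyl, H8 and the ring B oxygen on C9 are α.
Assumption: compounds 30–33 are written as the closed C9 hemiketals, taken to be the favoured ring–chain tautomers as in the target; the hydride of step 1 comes from sucrose through the yeast and is booked as CO2.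

**Fragment A: the six-membered C9 ketone (steps 1–12)**

Step 1
Reactants: 1 2,2-dimethylcyclopentane-1,3-dione
Product: 2 (S)-3-hydroxy-2,2-dimethylcyclopentan-1-one
Conditions: baker's yeast (Saccharomyces cerevisiae), sucrose, H2O, 30 °C
Reagents that add atoms: none
Why: Enzymatic desymmetrising reduction of one of the two homotopic carbonyls of the prochiral dione by the yeast ketoreductases, which should give the (S)-ketol and so set C15, the centre that later relays its configuration to C12.

Step 2
Reactants: 2 (S)-3-hydroxy-2,2-dimethylcyclopentan-1-one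
Product: 3 (S)-2,2-dimethyl-3-(triethylsilyloxy)cyclopentan-1-one
Conditions: Et3SiCl, imidazole, DMF, 0 °C → rt
Reagents that add atoms: chlorotriethylsilane CC[Si](Cl)(CC)CC
Why: Imidazole-assisted silylation of a secondary alcohol, chosen as triethylsilyl so that it can later be removed together with the C11 ether while a tert-butyldimethylsilyl ether stays.

Step 3
Reactants: 3 (S)-2,2-dimethyl-3-(triethylsilyloxy)cyclopentan-1-one
Product: 5 (4S)-5,5-dimethyl-4-(triethylsilyloxy)cyclopent-2-en-1-one, via trimethylsilyl enol ether 4 (not isolated)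
Conditions: LiN(i-Pr)2, THF, −78 °C; Me3SiCl; then Pd(OAc)2 (10 mol%), O2 (1 atm), DMSO, rt
Reagents that add atoms: none
Why: Saegusa–Ito oxidation, in which the ketone can enolise only towards C13 (C16 is quaternary) and the palladium enolate has β-hydrogens only on C14, so the C13=C14 enone should form without regiochemical ambiguity.

Step 4
Reactants: 5 (4S)-5,5-dimethyl-4-(triethylsilyloxy)cyclopent-2-en-1-one
Product: 6 (4S)-2-iodo-5,5-dimethyl-4-(triethylsilyloxy)cyclopent-2-en-1-one
Conditions: I2, pyridine, CH2Cl2, 0 °C → rt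
Reagents that add atoms: iodine [I][I]
Why: α-Iodination of an enone by the pyridine/iodine addition–elimination sequence (Baylis–Hillman-type addition of pyridine, iodination of the enolate, elimination), a standard reaction of 4-silyloxycyclopent-2-enones.

Step 5
Reactants: 6 (4S)-2-iodo-5,5-dimethyl-4-(triethylsilyloxy)cyclopent-2-en-1-one; 7 2-bromo-N-methoxy-N-methylacetamide
Product: 9 2-[(3S)-4,4-dimethyl-5-oxo-3-(triethylsilyloxy)cyclopent-1-en-1-yl]-N-methoxy-N-methylacetamide, via Reformatsky reagent 8 (not isolated)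
Conditions: 7, Zn dust, THF, rt; then 6, Pd(dba)2 (5 mol%), P(t-Bu)3 (5 mol%), THF, rt
Reagents that add atoms: none
Why: Negishi-type cross-coupling of a Reformatsky (zinc amide enolate) reagent with the alkenyl iodide on zerovalent palladium, which should outrun addition of the soft zinc enolate to the hindered enone and puts the C17–C9 unit on C13.

Step 6
Reactants: 9 2-[(3S)-4,4-dimethyl-5-oxo-3-(triethylsilyloxy)cyclopent-1-en-1-yl]-N-methoxy-N-methylacetamide; 10 vinylmagnesium bromide
Product: 12 1-[(3S,5R)-5-ethenyl-5-hydroxy-4,4-dimethyl-3-(triethylsilyloxy)cyclopent-1-en-1-yl]but-3-en-2-one, via chelated tetrahedral adduct 11 (not isolated)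
Conditions: 10 (3.5 equiv), LaCl3·2LiCl (0.3 equiv), THF, −78 → 0 °C; inverse quench into cold aq. NH4Cl
Reagents that add atoms: none
Why: Grignard addition twice, to the Weinreb amide (the chelated adduct holds until work-up and then gives the vinyl ketone) and 1,2 to the enone carbonyl (the lanthanum salt suppresses enolisation and conjugate addition), where the reagent should come anti to the C15 silyloxy group so that the C12 hydroxyl ends cis (β) to it.

Step 7
Reactants: 12 1-[(3S,5R)-5-ethenyl-5-hydroxy-4,4-dimethyl-3-(triethylsilyloxy)cyclopent-1-en-1-yl]but-3-en-2-one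
Product: 13 (2S,7aR)-7a-hydroxy-1,1-dimethyl-2-(triethylsilyloxy)-1,2,4,7a-tetrahydro-5H-inden-5-one (C9 ketone; C10=C11; C12 β-OH; C13=C14; C15 β-OSiEt3)
Conditions: second-generation Grubbs catalyst (H2IMes)(PCy3)Cl2Ru=CHPh (5 mol%), CH2Cl2, 40 °C
Reagents that add atoms: none
Why: Ring-closing metathesis of the vinyl ketone with the C12 vinyl group closes the six-membered ring at C10=C11 with loss of ethene, the trisubstituted C13=C14 alkene being too hindered to take part.

Step 8
Reactants: 13 (2S,7aR)-7a-hydroxy-1,1-dimethyl-2-(triethylsilyloxy)-1,2,4,7a-tetrahydro-5H-inden-5-one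
Product: 14 (2S,7aR)-1,1-dimethyl-2-(triethylsilyloxy)-7a-(trimethylsilyloxy)-1,2,4,7a-tetrahydro-5H-inden-5-one
Conditions: N-(trimethylsilyl)imidazole, CH2Cl2, rt
Reagents that add atoms: N-(trimethylsilyl)imidazole C[Si](C)(C)n1ccnc1
Why: Silylation of the hindered tertiary alcohol with a neutral silyl donor, which avoids both acid (ionisation of the doubly allylic C12–O bond and aromatisation of ring C) and a triflate/amine pair that could enolise the ketone.

Step 9
Reactants: 14 (2S,7aR)-1,1-dimethyl-2-(triethylsilyloxy)-7a-(trimethylsilyloxy)-1,2,4,7a-tetrahydro-5H-inden-5-one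
Product: 15 (2S,4S,7aR)-1,1,4-trimethyl-2-(triethylsilyloxy)-7a-(trimethylsilyloxy)-1,2,4,7a-tetrahydro-5H-inden-5-one (C17 α-methyl)
Conditions: LiN(i-Pr)2 (1.05 equiv), THF, −78 °C; MeI, −78 → −40 °C
Reagents that add atoms: iodomethane IC
Why: Kinetic α′-deprotonation of the cyclohexenone at C17 (C12 has no hydrogen) and C-alkylation of the cross-conjugated enolate, in which iodomethane should enter anti to the pseudo-axial C12 silyloxy group (1,3-related) to give the equatorial α-methyl, which is also the thermodynamic epimer at this enolisable centre.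

Step 10
Reactants: 15 (2S,4S,7aR)-1,1,4-trimethyl-2-(triethylsilyloxy)-7a-(trimethylsilyloxy)-1,2,4,7a-tetrahydro-5H-inden-5-one
Product: 16 10α,11α-dihydroxy ketone (C9 ketone; C10 α-OH; C11 α-OH; C12 β-OSiMe3; C13=C14; C15 β-OSiEt3; C17 α-CH3)
Conditions: OsO4 (5 mol%), N-methylmorpholine N-oxide, acetone/H2O, rt
Reagents that add atoms: N-methylmorpholine N-oxide C[N+]1([O-])CCOCC1; water O
Why: Catalytic syn-dihydroxylation, in which OsO4 should take the cis-disubstituted C10=C11 alkene rather than the trisubstituted C13=C14 alkene flanked by two fully substituted silyloxy-bearing carbons, and from the α face, anti to the allylic C12 silyloxy group, which sets the C10 α-hydroxyl of the target and a C11 hydroxyl that is oxidised later.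

Step 11
Reactants: 16 10α,11α-dihydroxy ketone
Product: 17 10-O-tert-butyldimethylsilyl ether of 16 (C11 α-OH free)
Conditions: t-BuMe2SiCl, imidazole, DMF, 0 °C → rt
Reagents that add atoms: tert-butyldimethylsilyl chloride CC(C)(C)[Si](C)(C)Cl
Why: Selective silylation of the less hindered and more acidic C10 hydroxyl (equatorial, α to the ketone) over the axial C11 hydroxyl next to the quaternary C12.

Step 12
Reactants: 17 10-O-tert-butyldimethylsilyl ether of 16
Product: 18 silyl-protected hydrindenone (six-membered C9 ketone; C10 α-OSi(t-Bu)Me2; C11 α-OSiEt3; C12 β-OSiMe3; C13=C14; C15 β-OSiEt3; C16 Me2; C17 α-CH3)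
Conditions: Et3SiOTf, 2,6-lutidine, CH2Cl2, −78 → 0 °C
Reagents that add atoms: triethylsilyl trifluoromethanesulfonate CC[Si](CC)(CC)OS(=O)(=O)C(F)(F)F
Why: Forcing silylation of the remaining hindered secondary alcohol with a silyl triflate and a hindered base at low temperature, conditions that should leave the ketone un-enolised.

**Fragment B: the diazoalkane (steps 13–18)**

Step 13
Reactants: 19 4-hydroxy-5,6-dimethyl-2H-pyran-2-one; 20 3-bromoprop-1-ene
Product: 21 5,6-dimethyl-4-(prop-2-en-1-yloxy)-2H-pyran-2-one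
Conditions: K2CO3, acetone, reflux
Reagents that add atoms: none
Why: Williamson-type O-alkylation of the vinylogous acid at the C4 oxygen of the 4-hydroxy-2-pyranone.

Step 14
Reactants: 21 5,6-dimethyl-4-(prop-2-en-1-yloxy)-2H-pyran-2-one
Product: 22 4-hydroxy-5,6-dimethyl-3-(prop-2-en-1-yl)-2H-pyran-2-one
Conditions: chlorobenzene, 130 °C
Reagents that add atoms: none
Why: Claisen rearrangement ([3,3]) of the allyl vinylogous ester to the only free ortho position C3 (C5 is blocked by methyl), followed by tautomerisation back to the 4-hydroxy-2-pyranone.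

Step 15
Reactants: 22 4-hydroxy-5,6-dimethyl-3-(prop-2-en-1-yl)-2H-pyran-2-one
Product: 23 4-(benzyloxy)-5,6-dimethyl-3-(prop-2-en-1-yl)-2H-pyran-2-one
Conditions: BnOH, PPh3, DIAD, THF, 0 °C → rt
Reagents that add atoms: benzyl alcohol OCc1ccccc1
Why: Mitsunobu O-alkylation, which for 4-hydroxy-2-pyranones goes at the C4 oxygen and avoids the 2-alkoxy-4-pyranone isomer that basic alkylation of this flanked position could give.

Step 16
Reactants: 23 4-(benzyloxy)-5,6-dimethyl-3-(prop-2-en-1-yl)-2H-pyran-2-one
Product: 24 2-[4-(benzyloxy)-5,6-dimethyl-2-oxo-2H-pyran-3-yl]acetaldehyde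
Conditions: OsO4 (2 mol%), NaIO4, 2,6-lutidine, dioxane/H2O, rt
Reagents that add atoms: sodium periodate [Na+].[O-]I(=O)(=O)=O; water O
Why: Lemieux–Johnson oxidation, in which OsO4 dihydroxylates the terminal alkene much faster than the tetrasubstituted electron-poor pyranone double bonds and periodate cleaves the diol to the aldehyde.

Step 17
Reactants: 24 2-[4-(benzyloxy)-5,6-dimethyl-2-oxo-2H-pyran-3-yl]acetaldehyde
Product: 25 4-(benzyloxy)-3-(2-hydrazinylideneethyl)-5,6-dimethyl-2H-pyran-2-one
Conditions: N2H4·H2O (5 equiv), EtOH, 0 °C; used at once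
Reagents that add atoms: hydrazine NN
Why: Condensation of the aldehyde with excess hydrazine at low temperature, where the excess suppresses azine formation and the pyranone, which reacts with hydrazine only on heating, should be left alone.

Step 18
Reactants: 25 4-(benzyloxy)-3-(2-hydrazinylideneethyl)-5,6-dimethyl-2H-pyran-2-one
Product: 26 4-(benzyloxy)-3-(2-diazoethyl)-5,6-dimethyl-2H-pyran-2-one
Conditions: DMSO, (COCl)2, CH2Cl2, −78 °C; then 25, Et3N, −78 °C; cold filtration, solution used at once
Reagents that add atoms: none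
Why: Swern-type dehydrogenation of the hydrazone with activated dimethyl sulfoxide (N-sulfonium formation, then base-induced loss of dimethyl sulfide), which should give the non-stabilised diazoalkane at a temperature low enough for it to survive until use.

**Union and endgame (steps 19–23)**

Step 19
Reactants: 18 silyl-protected hydrindenone; 26 4-(benzyloxy)-3-(2-diazoethyl)-5,6-dimethyl-2H-pyran-2-one
Product: 28 ring-expanded cycloheptanone (C9 ketone; C8 β-CH2-(4-benzyloxy-5,6-dimethyl-2-oxo-2H-pyran-3-yl); C10 α-OSi(t-Bu)Me2; C11 α-OSiEt3; C12 β-OSiMe3; C15 β-OSiEt3; C17 α-CH3), via C8-epimeric cycloheptanone 27 (not isolated)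
Conditions: Sc(OTf)3 (10 mol%), CH2Cl2, −78 → −20 °C, slow addition of cold 26 (2 equiv); then DBU (0.2 equiv), 0 °C → rt
Reagents that add atoms: none
Why: Sc(OTf)3 (trivalent scandium) activates the C9 carbonyl of 18, the diazo carbon C8 of 26 adds to it, and in the diazonium alkoxide the ring bond C9–C17 lying anti to the leaving N2 shifts from C9 to C8, so that C8–C9 and C8–C17 are formed and N2 is lost. The closest known reaction is the scandium triflate-catalysed homologation of cycloalkanones with non-stabilised monosubstituted diazoalkanes, a Tiffeneau–Demjanov-type ring expansion. Ring C reaches its seven-membered size by this 1,2-alkyl shift inside the six-membered ring (ring expansion by one carbon), not by a cyclisation. C17 migrates with retention, and the new centre C8, being α to the C9 ketone, is set under thermodynamic control in the DBU stage, where the C7 branch should settle β, trans to the neighbouring C17 methyl (27 converts into 28 through the enol). The step needs migration of C17 and not of C10, which the substrate secures because C17 is an electron-rich allylic carbon while C10 carries an inductively withdrawing silyloxy group, and it needs C9 as the only reacting site, which is secured because C15 is a silyl ether and not a ketone (no second carbonyl, no vinylogous 1,3-dicarbonyl C17–H to protonate the diazoalkane or to epimerise). The benzyl ether on O4 keeps the acidic pyranone hydroxyl from being O-alkylated by the diazoalkane.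

Step 20
Reactants: 28 ring-expanded cycloheptanone
Product: 30 protected hemiketal (ring B closed; C9 β-OH; C10 α-OSi(t-Bu)Me2; C11 α-OSiEt3; C12 β-OSiMe3; C15 β-OSiEt3), via debenzylated hydroxy ketone 29 (not isolated)
Conditions: H2 (1 atm), Pd/C (5 wt%), EtOAc, rt
Reagents that add atoms: none
Why: Hydrogenolysis of the benzyl vinylogous ester (fast, so the hindered trisubstituted C13=C14 alkene should survive), after which the C4 hydroxyl adds to the C9 ketone (6-exo-trig) to close ring B as the hemiketal, whose C9 configuration is set thermodynamically (trans ring fusion, axial anomeric hydroxyl).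

Step 21
Reactants: 30 protected hemiketal
Product: 31 triol (C11 α-OH; C12 β-OH; C15 β-OH; C10 α-OSi(t-Bu)Me2 kept)
Conditions: HF·pyridine, pyridine, THF, 0 °C → rt
Reagents that add atoms: none
Why: Buffered fluoride desilylation, which cleaves triethylsilyl and trimethylsilyl ethers much faster than a secondary tert-butyldimethylsilyl ether, so C11, C12 and C15 are freed while C10 stays protected.

Step 22
Reactants: 31 triol
Product: 32 diketone (C11 ketone; C13=C14–C15=O enone; C12 β-OH; C10 α-OSi(t-Bu)Me2)
Conditions: IBX, DMSO, rt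
Reagents that add atoms: none
Why: IBX oxidation of the two secondary alcohols (C11, and allylic C15 to the enone), a reagent that does not cleave the C11/C12 glycol and leaves the tertiary and hemiketal hydroxyls untouched.

Step 23
Reactants: 32 diketone
Product: 33 CNP0525404.1
Conditions: HF (48% aq.), MeCN, 0 °C
Reagents that add atoms: none
Why: Acidic fluoride desilylation of the last silyl ether under non-basic conditions, which the base-sensitive α-ketol and hemiketal of the target should tolerate.

**Compound list**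
1 | 2,2-dimethylcyclopentane-1,3-dione | CC1(C)C(=O)CCC1=O | starting material
2 | (S)-3-hydroxy-2,2-dimethylcyclopentan-1-one | CC1(C)C(=O)CC[C@@H]1O | intermediate
3 | (S)-2,2-dimethyl-3-(triethylsilyloxy)cyclopentan-1-one | CC1(C)C(=O)CC[C@@H]1O[Si](CC)(CC)CC | intermediate
4 | (4S)-5,5-dimethyl-4-(triethylsilyloxy)-1-(trimethylsilyloxy)cyclopent-1-ene | CC1(C)C(O[Si](C)(C)C)=CC[C@@H]1O[Si](CC)(CC)CC | intermediate (not isolated)
5 | (4S)-5,5-dimethyl-4-(triethylsilyloxy)cyclopent-2-en-1-one | CC1(C)C(=O)C=C[C@@H]1O[Si](CC)(CC)CC | intermediate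
6 | (4S)-2-iodo-5,5-dimethyl-4-(triethylsilyloxy)cyclopent-2-en-1-one | CC1(C)C(=O)C(I)=C[C@@H]1O[Si](CC)(CC)CC | intermediate
7 | 2-bromo-N-methoxy-N-methylacetamide | CON(C)C(=O)CBr | starting material
8 | bromo{2-[methoxy(methyl)amino]-2-oxoethyl}zinc | CON(C)C(=O)C[Zn]Br | intermediate (not isolated)
9 | 2-[(3S)-4,4-dimethyl-5-oxo-3-(triethylsilyloxy)cyclopent-1-en-1-yl]-N-methoxy-N-methylacetamide | CON(C)C(=O)CC1=C[C@H](O[Si](CC)(CC)CC)C(C)(C)C1=O | intermediate
10 | vinylmagnesium bromide | C=C[Mg]Br | starting material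
11 | chelated tetrahedral adduct, bis(bromomagnesium) salt (C12 alkoxide; C9 N-methoxy-N-methyl hemiaminal alkoxide) | C=CC(O[Mg]Br)(N(C)OC)CC1=C[C@H](O[Si](CC)(CC)CC)C(C)(C)[C@@]1(O[Mg]Br)C=C | intermediate (not isolated)
12 | 1-[(3S,5R)-5-ethenyl-5-hydroxy-4,4-dimethyl-3-(triethylsilyloxy)cyclopent-1-en-1-yl]but-3-en-2-one | C=CC(=O)CC1=C[C@H](O[Si](CC)(CC)CC)C(C)(C)[C@@]1(O)C=C | intermediate
13 | (2S,7aR)-7a-hydroxy-1,1-dimethyl-2-(triethylsilyloxy)-1,2,4,7a-tetrahydro-5H-inden-5-one | O=C1C=C[C@@]2(O)C(=C[C@H](O[Si](CC)(CC)CC)C2(C)C)C1 | intermediate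
14 | (2S,7aR)-1,1-dimethyl-2-(triethylsilyloxy)-7a-(trimethylsilyloxy)-1,2,4,7a-tetrahydro-5H-inden-5-one | O=C1C=C[C@@]2(O[Si](C)(C)C)C(=C[C@H](O[Si](CC)(CC)CC)C2(C)C)C1 | intermediate
15 | (2S,4S,7aR)-1,1,4-trimethyl-2-(triethylsilyloxy)-7a-(trimethylsilyloxy)-1,2,4,7a-tetrahydro-5H-inden-5-one | O=C1C=C[C@@]2(O[Si](C)(C)C)C(=C[C@H](O[Si](CC)(CC)CC)C2(C)C)[C@@H]1C | intermediate
16 | 10α,11α-dihydroxy ketone (C12 β-OSiMe3; C15 β-OSiEt3; C17 α-CH3) | O=C1[C@H](O)[C@H](O)[C@@]2(O[Si](C)(C)C)C(=C[C@H](O[Si](CC)(CC)CC)C2(C)C)[C@@H]1C | intermediate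
17 | 10-O-tert-butyldimethylsilyl ether of 16 | O=C1[C@H](O[Si](C)(C)C(C)(C)C)[C@H](O)[C@@]2(O[Si](C)(C)C)C(=C[C@H](O[Si](CC)(CC)CC)C2(C)C)[C@@H]1C | intermediate
18 | silyl-protected hydrindenone (key-step ketone) | O=C1[C@H](O[Si](C)(C)C(C)(C)C)[C@H](O[Si](CC)(CC)CC)[C@@]2(O[Si](C)(C)C)C(=C[C@H](O[Si](CC)(CC)CC)C2(C)C)[C@@H]1C | intermediate
19 | 4-hydroxy-5,6-dimethyl-2H-pyran-2-one | Cc1oc(=O)cc(O)c1C | starting material
20 | 3-bromoprop-1-ene | C=CCBr | starting material
21 | 5,6-dimethyl-4-(prop-2-en-1-yloxy)-2H-pyran-2-one | Cc1oc(=O)cc(OCC=C)c1C | intermediate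
22 | 4-hydroxy-5,6-dimethyl-3-(prop-2-en-1-yl)-2H-pyran-2-one | Cc1oc(=O)c(CC=C)c(O)c1C | intermediate
23 | 4-(benzyloxy)-5,6-dimethyl-3-(prop-2-en-1-yl)-2H-pyran-2-one | Cc1oc(=O)c(CC=C)c(OCc2ccccc2)c1C | intermediate
24 | 2-[4-(benzyloxy)-5,6-dimethyl-2-oxo-2H-pyran-3-yl]acetaldehyde | Cc1oc(=O)c(CC=O)c(OCc2ccccc2)c1C | intermediate
25 | 4-(benzyloxy)-3-(2-hydrazinylideneethyl)-5,6-dimethyl-2H-pyran-2-one | Cc1oc(=O)c(CC=NN)c(OCc2ccccc2)c1C | intermediate
26 | 4-(benzyloxy)-3-(2-diazoethyl)-5,6-dimethyl-2H-pyran-2-one | Cc1oc(=O)c(CC=[N+]=[N-])c(OCc2ccccc2)c1C | intermediate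
27 | C8 epimer of 28 (C7 branch α) | Cc1oc(=O)c(c(OCc2ccccc2)c1C)C[C@H]1[C@@H](C)C3=C[C@H](O[Si](CC)(CC)CC)C(C)(C)[C@@]3(O[Si](C)(C)C)[C@@H](O[Si](CC)(CC)CC)[C@@H](O[Si](C)(C)C(C)(C)C)C1=O | intermediate (not isolated)
28 | ring-expanded cycloheptanone with the benzyl-protected pyranone on C7 | Cc1oc(=O)c(c(OCc2ccccc2)c1C)C[C@@H]1[C@@H](C)C3=C[C@H](O[Si](CC)(CC)CC)C(C)(C)[C@@]3(O[Si](C)(C)C)[C@@H](O[Si](CC)(CC)CC)[C@@H](O[Si](C)(C)C(C)(C)C)C1=O | intermediate
29 | debenzylated open-chain hydroxy ketone | Cc1oc(=O)c(c(O)c1C)C[C@@H]1[C@@H](C)C3=C[C@H](O[Si](CC)(CC)CC)C(C)(C)[C@@]3(O[Si](C)(C)C)[C@@H](O[Si](CC)(CC)CC)[C@@H](O[Si](C)(C)C(C)(C)C)C1=O | intermediate (not isolated)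
30 | protected hemiketal (rings A–D complete) | Cc1oc(=O)c2c(c1C)O[C@]1(O)[C@H](O[Si](C)(C)C(C)(C)C)[C@H](O[Si](CC)(CC)CC)[C@@]3(O[Si](C)(C)C)C(=C[C@H](O[Si](CC)(CC)CC)C3(C)C)[C@H](C)[C@H]1C2 | intermediate
31 | 11,12,15-triol with C10 α-OSi(t-Bu)Me2 | Cc1oc(=O)c2c(c1C)O[C@]1(O)[C@H](O[Si](C)(C)C(C)(C)C)[C@H](O)[C@@]3(O)C(=C[C@H](O)C3(C)C)[C@H](C)[C@H]1C2 | intermediate
32 | 11,15-diketone with C10 α-OSi(t-Bu)Me2 | Cc1oc(=O)c2c(c1C)O[C@]1(O)[C@H](O[Si](C)(C)C(C)(C)C)C(=O)[C@@]3(O)C(=CC(=O)C3(C)C)[C@H](C)[C@H]1C2 | intermediate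
33 | CNP0525404.1 | Cc1oc(=O)c2c(c1C)O[C@]1(O)[C@H](O)C(=O)[C@@]3(O)C(=CC(=O)C3(C)C)[C@H](C)[C@H]1C2 | target

**Count**
Total: 23 steps. Longest linear sequence: 17 steps (steps 1–12, then 19–23); the diazoalkane branch (steps 13–18) joins at step 19.

**Steps most likely to fail**

1. Step 19. The non-stabilised diazoalkane may decompose (1,2-hydride shift from C7 to a 3-vinylpyranone, azine formation) faster than it adds to the doubly α-branched C9 ketone, and migration of C10 or epoxide formation may compete. The fallback replaces insertion of the whole fragment by a one-carbon homologation followed by a conjugate addition. It sets out from 18: homologation with trimethylsilyldiazomethane and AlMe3 (CH2Cl2, −78 °C) should give the α-trimethylsilyl cycloheptanone F1, which is C-desilylated on wet silica gel to the cycloheptanone F2 (C8 = CH2). α-Methylenation at C8 with paraformaldehyde and diisopropylammonium trifluoroacetate (THF, reflux) should give the α-methylene ketone F3. Michael addition of hydroxypyranone 19 through C3 (cat. Et3N, MeCN, rt, the warfarin-type addition of 4-hydroxypyranones to enones) then forms C3–C7, C8 is protonated under thermodynamic control and the pyranone hydroxyl closes onto C9. The route is rejoined at hemiketal 30.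

2. Step 5. The zinc enolate may add to the enone (1,2 or conjugate) or the alkenylpalladium intermediate may be protodeiodinated before transmetalation. The fallback builds the same ring through an allyl group and sets out from 6: Stille coupling with allyltributylstannane (Pd2(dba)3, AsPh3, DMF) should give the 2-allyl enone F4, and Lemieux–Johnson cleavage (OsO4 cat., NaIO4, 2,6-lutidine) the aldehyde F5. Vinylmagnesium bromide with LaCl3·2LiCl adds to aldehyde and ketone to give the dienediol F6 (C9 epimers), ring-closing metathesis with the second-generation Grubbs catalyst gives the cyclohexenol F7, and MnO2 oxidises its secondary allylic alcohol. The route is rejoined at enone 13.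

3. Step 9. Proton exchange between enolate and product may lead to double methylation at C17, or alkylation may occur from the β face. The fallback brings the methyl in with the two-carbon unit and lets C17 settle thermodynamically; it sets out from 6 and uses the coupling of step 5, which by then is known to work. The zinc reagent F8, made from 2-bromo-N-methoxy-N-methylpropanamide and Zn, is coupled with 6 (Pd(dba)2, P(t-Bu)3) to the C17-methyl Weinreb amide F9 (both C17 epimers). Double vinyl addition as in step 6 gives the hydroxy dienone F10. Ring-closing metathesis followed by DBU equilibration of the enolisable C17 should give the 17α-methyl enone F11 (equatorial methyl, trans to the C12 hydroxyl). Silylation with N-(trimethylsilyl)imidazole rejoins the route at 15.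

Further compounds
F1 | step 19 | α-trimethylsilyl cycloheptanone (C8 bearing SiMe3) | O=C1C([Si](C)(C)C)[C@@H](C)C3=C[C@H](O[Si](CC)(CC)CC)C(C)(C)[C@@]3(O[Si](C)(C)C)[C@@H](O[Si](CC)(CC)CC)[C@H]1O[Si](C)(C)C(C)(C)C
F2 | step 19 | cycloheptanone (C8 = CH2) | O=C1C[C@@H](C)C3=C[C@H](O[Si](CC)(CC)CC)C(C)(C)[C@@]3(O[Si](C)(C)C)[C@@H](O[Si](CC)(CC)CC)[C@H]1O[Si](C)(C)C(C)(C)C
F3 | step 19 | α-methylene ketone (C8=C7H2) | O=C1C(=C)[C@@H](C)C3=C[C@H](O[Si](CC)(CC)CC)C(C)(C)[C@@]3(O[Si](C)(C)C)[C@@H](O[Si](CC)(CC)CC)[C@H]1O[Si](C)(C)C(C)(C)C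
F4 | step 5 | (4S)-5,5-dimethyl-2-(prop-2-en-1-yl)-4-(triethylsilyloxy)cyclopent-2-en-1-one | CC1(C)C(=O)C(CC=C)=C[C@@H]1O[Si](CC)(CC)CC
F5 | step 5 | 2-[(3S)-4,4-dimethyl-5-oxo-3-(triethylsilyloxy)cyclopent-1-en-1-yl]acetaldehyde | CC1(C)C(=O)C(CC=O)=C[C@@H]1O[Si](CC)(CC)CC
F6 | step 5 | dienediol (C12 β-OH and vinyl; C9 carbinol, both epimers) | C=CC(O)CC1=C[C@H](O[Si](CC)(CC)CC)C(C)(C)[C@@]1(O)C=C
F7 | step 5 | cyclohexenol (C9–OH, both epimers; C10=C11; C12 β-OH) | OC1C=C[C@@]2(O)C(=C[C@H](O[Si](CC)(CC)CC)C2(C)C)C1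
F8 | step 9 | bromo{1-[methoxy(methyl)amino]-1-oxopropan-2-yl}zinc | CON(C)C(=O)C(C)[Zn]Br
F9 | step 9 | C17-methyl Weinreb amide (both C17 epimers) | CON(C)C(=O)C(C)C1=C[C@H](O[Si](CC)(CC)CC)C(C)(C)C1=O
F10 | step 9 | C17-methyl hydroxy dienone (both C17 epimers) | C=CC(=O)C(C)C1=C[C@H](O[Si](CC)(CC)CC)C(C)(C)[C@@]1(O)C=C
F11 | step 9 | 17α-methyl enone with free C12 β-OH | O=C1C=C[C@@]2(O)C(=C[C@H](O[Si](CC)(CC)CC)C2(C)C)[C@@H]1C
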